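## Retrosynthetic overview

1. The target is a (3S,6R)-6-methoxy-1,2-dioxane-3-acetic acid whose ketal carbon C6 carries a C16 (E)-dienyne chain. The acid comes from a primary alcohol, and the dioxane (the only ring, closed in step 14) comes from an acyclic (S)-hydroperoxide and a C6 dimethyl ketal by acid transketalisation.
2. The C3–O–O bond comes from SN2 inversion of an (R)-mesylate by hydroperoxide anion; the (R)-carbinol comes from Noyori hydrogenation of methyl 3-oxohept-6-enoate.
3. Key disconnection: the bond between the first and the second CH2 of the side chain (ring–CH2–CH2). It is made by decarboxylative radical–polar crossover coupling of the N-acyloxyphthalimide of (E)-hexadeca-6,15-dien-4-ynoic acid with a 2-methoxy-1-alkene, methanol capturing the cation as the C6 dimethyl ketal.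
4. Enabling feature: C6, the ring carbon that bears OMe and the ring O–O, is at the ketone oxidation level, so C6 and its exocyclic CH2 can be carried as the enol ether unit CH2=C(OMe)–. The next chain CH2 is insulated from the alkyne by one more CH2, so it is a plain primary radical available from a carboxylic acid.
5. Fragments: the enol ether mesylate from methyl acetoacetate and allyl bromide (steps 1–7); the acid from dec-9-enal by Takai olefination and Sonogashira coupling (steps 8–11).

Key step: step 12

Remark: the (6R) ketal configuration (methoxy axial, both carbon substituents equatorial on the dioxane chair) is taken to be the thermodynamically preferred epimer, so C6 is set by equilibration and only C3 by asymmetric synthesis.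

## Route

Step 1
Reactants: 1 methyl acetoacetate; 2 allyl bromide
Product: 3 methyl 3-oxohept-6-enoate
Conditions: LDA (2.1 equiv), THF, −78 → 0 °C; then 2, 0 °C; aq. HCl
Reagents that add atoms: none
Why: γ-Alkylation of the acetoacetate dianion, which should react with the allylic bromide only at its more basic terminal carbon.

Step 2
Reactants: 3 methyl 3-oxohept-6-enoate
Product: 4 methyl (R)-3-hydroxyhept-6-enoate
Conditions: [RuCl2((R)-BINAP)] (0.5 mol %), H2 (3–4 atm), MeOH, 50 °C
Reagents that add atoms: none
Why: Noyori asymmetric hydrogenation of a β-keto ester, in which the ester-chelated (R)-BINAP–Ru hydride should add to one ketone face and set the (R) carbinol centre (same sense as methyl acetoacetate to (R)-3-hydroxybutanoate), the isolated terminal alkene being much slower to reduce at this pressure.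

Step 3
Reactants: 4 methyl (R)-3-hydroxyhept-6-enoate
Product: 5 (R)-hept-6-ene-1,3-diol
Conditions: LiAlH4, THF, 0 °C; aq. NaOH work-up
Reagents that add atoms: none
Why: Hydride reduction of the ester to the primary alcohol, which does not involve the stereocentre or the alkene.

Step 4
Reactants: 5 (R)-hept-6-ene-1,3-diol
Product: 6 (R)-1-[(tert-butyldimethylsilyl)oxy]hept-6-en-3-ol
Conditions: TBSCl (1.05 equiv), imidazole, CH2Cl2, 0 °C
Reagents that add atoms: tert-butyldimethylsilyl chloride, CC(C)(C)[Si](C)(C)Cl
Why: Selective silylation of the less hindered primary hydroxyl of a 1,3-diol.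

Step 5
Reactants: 6 (R)-1-[(tert-butyldimethylsilyl)oxy]hept-6-en-3-ol
Product: 7 (R)-1-[(tert-butyldimethylsilyl)oxy]hept-6-en-3-yl methanesulfonate
Conditions: MsCl, Et3N, CH2Cl2, 0 °C
Reagents that add atoms: methanesulfonyl chloride, CS(=O)(=O)Cl
Why: Sulfonylation at oxygen, so the carbinol carbon keeps its (R) configuration and becomes the leaving-group carbon for the later inversion.

Step 6
Reactants: 7 (R)-1-[(tert-butyldimethylsilyl)oxy]hept-6-en-3-yl methanesulfonate
Product: 8 (R)-1-[(tert-butyldimethylsilyl)oxy]-6-oxoheptan-3-yl methanesulfonate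
Conditions: PdCl2 (10 mol %), CuCl, O2 (1 atm), DMF/H2O 7:1, rt
Reagents that add atoms: water, O (source of the carbonyl oxygen; O2 is the terminal oxidant)
Why: Tsuji–Wacker oxidation, in which Markovnikov hydroxypalladation of the terminal alkene should give the methyl ketone and leave mesylate and silyl ether untouched.

Step 7
Reactants: 8 (R)-1-[(tert-butyldimethylsilyl)oxy]-6-oxoheptan-3-yl methanesulfonate
Product: 10 (R)-1-[(tert-butyldimethylsilyl)oxy]-6-methoxyhept-6-en-3-yl methanesulfonate, via dimethyl ketal 9 (not isolated)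
Conditions: MeOSiMe3 (2.5 equiv), TMSOTf (5 mol %), CH2Cl2, −78 °C; then iPr2NEt (1.5 equiv), TMSOTf (1.2 equiv), −20 °C → rt; Et3N quench
Reagents that add atoms: methoxytrimethylsilane, CO[Si](C)(C)C
Why: Noyori ketalisation followed in the same flask by TMSOTf/amine elimination of the ketal, in which the hindered base should deprotonate the oxocarbenium ion at the unhindered methyl group and give the less substituted 2-methoxy-1-alkene.

Step 8
Reactants: 11 dec-9-enal
Product: 12 (E)-1-iodoundeca-1,10-diene
Conditions: CrCl2 (6 equiv), CHI3 (2 equiv), THF, 0 °C → rt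
Reagents that add atoms: iodoform, IC(I)I
Why: Takai olefination, in which the gem-dichromium carbenoid from iodoform should convert the aldehyde into the (E)-vinyl iodide.

Step 9
Reactants: 12 (E)-1-iodoundeca-1,10-diene; 13 methyl pent-4-ynoate
Product: 14 methyl (E)-hexadeca-6,15-dien-4-ynoate
Conditions: PdCl2(PPh3)2 (2 mol %), CuI (4 mol %), Et3N, THF, rt
Reagents that add atoms: none
Why: Sonogashira coupling of a vinyl iodide with a terminal alkyne, which proceeds with retention of the (E) geometry.

Step 10
Reactants: 14 methyl (E)-hexadeca-6,15-dien-4-ynoate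
Product: 15 (E)-hexadeca-6,15-dien-4-ynoic acid
Conditions: LiOH, THF/H2O, rt; then 1 M HCl
Reagents that add atoms: lithium hydroxide, [Li+].[OH-]
Why: Saponification of a methyl ester under conditions that do not touch the enyne or the terminal alkene.

Step 11
Reactants: 15 (E)-hexadeca-6,15-dien-4-ynoic acid
Product: 16 1,3-dioxoisoindolin-2-yl (E)-hexadeca-6,15-dien-4-ynoate
Conditions: N-hydroxyphthalimide, DIC, DMAP (cat.), CH2Cl2, rt
Reagents that add atoms: N-hydroxyphthalimide, O=C1c2ccccc2C(=O)N1O
Why: Carbodiimide esterification, which should give the redox-active N-acyloxyphthalimide.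

Step 12
Reactants: 16 1,3-dioxoisoindolin-2-yl (E)-hexadeca-6,15-dien-4-ynoate; 10 (R)-1-[(tert-butyldimethylsilyl)oxy]-6-methoxyhept-6-en-3-yl methanesulfonate
Product: 17 (3R,12E)-1-[(tert-butyldimethylsilyl)oxy]-6,6-dimethoxydocosa-12,21-dien-10-yn-3-yl methanesulfonate
Conditions: fac-Ir(ppy)3 (1 mol %), 10 (3 equiv, excess recovered), MeOH/CH2Cl2 1:4, NaHCO3, blue LEDs (450 nm), rt, degassed, 16 added slowly
Reagents that add atoms: methanol, CO
Why: Proposed new method: Photoexcited fac-Ir(ppy)3 should transfer an electron to the N-acyloxyphthalimide 16, which fragments to CO2, phthalimide anion and the primary homopropargylic radical; this radical adds to the unsubstituted CH2 terminus of the 1,1-disubstituted enol ether 10, and the resulting tertiary α-methoxyalkyl radical is oxidised by Ir(IV) to the oxocarbenium ion, which methanol captures as the dimethyl ketal (redox-neutral radical–polar crossover). The closest known reaction type is the photoredox decarboxylative oxyalkylation of styrenes and the alkylation of enamides and aryl silyl enol ethers with N-acyloxyphthalimides; new here is an unactivated primary radical on a purely aliphatic enol ether. No ring is closed and no stereocentre is created, because the ketal carbon carries two methoxy groups, and the mesylate-bearing centre is a spectator. The step needs the weakly nucleophilic radical to attack the electron-rich enol ether faster than the internal enyne and the terminal alkene of its own chain; the excess of enol ether, its sterically open CH2 terminus, the oxygen stabilisation of the adduct radical and the slow addition of 16 are meant to secure this. Methanol in large excess should outcompete phthalimide anion and a second enol ether molecule for the cation, and rapid oxidation of the α-alkoxy radical should suppress oligomerisation.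

Step 13
Reactants: 17 (3R,12E)-1-[(tert-butyldimethylsilyl)oxy]-6,6-dimethoxydocosa-12,21-dien-10-yn-3-yl methanesulfonate
Product: 18 tert-butyl{[(3S,12E)-3-hydroperoxy-6,6-dimethoxydocosa-12,21-dien-10-yn-1-yl]oxy}dimethylsilane
Conditions: 50% H2O2 (excess), KOH, MeOH/THF, 0 °C → rt
Reagents that add atoms: hydrogen peroxide, OO
Why: SN2 displacement of a secondary sulfonate by hydroperoxide anion, which should invert the (R) centre to the (S)-hydroperoxide while the ketal and silyl ether are stable to base.

Step 14
Reactants: 18 tert-butyl{[(3S,12E)-3-hydroperoxy-6,6-dimethoxydocosa-12,21-dien-10-yn-1-yl]oxy}dimethylsilane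
Product: 20 2-[(3S,6R)-6-[(E)-hexadeca-6,15-dien-4-yn-1-yl]-6-methoxy-1,2-dioxan-3-yl]ethan-1-ol, via silyl ether 19 (not isolated)
Conditions: CSA (10 mol %), MeOH/CH2Cl2 1:1, 0 °C → rt
Reagents that add atoms: methanol, CO (solvent; it exchanges with the methoxy group at C6 during the equilibration)
Why: Acid-catalysed transketalisation, in which the hydroperoxide oxygen closes the 1,2-dioxane by 6-exo attack on the C6 oxocarbenium ion, the peroxyketal equilibrates through the cyclic peroxycarbenium ion to the anomerically stabilised chair with axial methoxy and equatorial carbon substituents (6R), and the primary TBS ether is methanolysed.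

Step 15
Reactants: 20 2-[(3S,6R)-6-[(E)-hexadeca-6,15-dien-4-yn-1-yl]-6-methoxy-1,2-dioxan-3-yl]ethan-1-ol
Product: 21 2-[(3S,6R)-6-[(E)-hexadeca-6,15-dien-4-yn-1-yl]-6-methoxy-1,2-dioxan-3-yl]acetic acid
Conditions: TEMPO (20 mol %), PhI(OAc)2 (2.2 equiv), MeCN/pH 7 phosphate buffer 1:1, rt
Reagents that add atoms: water, O (second oxygen of the carboxyl group)
Why: TEMPO/PhI(OAc)2 oxidation of a primary alcohol to the acid via the aldehyde hydrate, an oxoammonium oxidation that should leave the dialkyl peroxide, the enyne and the terminal alkene intact.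

## Compound list

1 | methyl acetoacetate | CC(=O)CC(=O)OC | starting material
2 | allyl bromide | C=CCBr | starting material
3 | methyl 3-oxohept-6-enoate | C=CCCC(=O)CC(=O)OC | intermediate
4 | methyl (R)-3-hydroxyhept-6-enoate | C=CCC[C@@H](O)CC(=O)OC | intermediate
5 | (R)-hept-6-ene-1,3-diol | C=CCC[C@@H](O)CCO | intermediate
6 | (R)-1-[(tert-butyldimethylsilyl)oxy]hept-6-en-3-ol | C=CCC[C@@H](O)CCO[Si](C)(C)C(C)(C)C | intermediate
7 | (R)-1-[(tert-butyldimethylsilyl)oxy]hept-6-en-3-yl methanesulfonate | C=CCC[C@@H](OS(C)(=O)=O)CCO[Si](C)(C)C(C)(C)C | intermediate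
8 | (R)-1-[(tert-butyldimethylsilyl)oxy]-6-oxoheptan-3-yl methanesulfonate | CC(=O)CC[C@@H](OS(C)(=O)=O)CCO[Si](C)(C)C(C)(C)C | intermediate
9 | (R)-1-[(tert-butyldimethylsilyl)oxy]-6,6-dimethoxyheptan-3-yl methanesulfonate | CC(OC)(OC)CC[C@@H](OS(C)(=O)=O)CCO[Si](C)(C)C(C)(C)C | intermediate (not isolated)
10 | (R)-1-[(tert-butyldimethylsilyl)oxy]-6-methoxyhept-6-en-3-yl methanesulfonate | C=C(OC)CC[C@@H](OS(C)(=O)=O)CCO[Si](C)(C)C(C)(C)C | intermediate
11 | dec-9-enal | C=CCCCCCCCC=O | starting material
12 | (E)-1-iodoundeca-1,10-diene | C=CCCCCCCC/C=C/I | intermediate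
13 | methyl pent-4-ynoate | C#CCCC(=O)OC | starting material
14 | methyl (E)-hexadeca-6,15-dien-4-ynoate | C=CCCCCCCC/C=C/C#CCCC(=O)OC | intermediate
15 | (E)-hexadeca-6,15-dien-4-ynoic acid | C=CCCCCCCC/C=C/C#CCCC(=O)O | intermediate
16 | 1,3-dioxoisoindolin-2-yl (E)-hexadeca-6,15-dien-4-ynoate | C=CCCCCCCC/C=C/C#CCCC(=O)ON1C(=O)c2ccccc2C1=O | intermediate
17 | (3R,12E)-1-[(tert-butyldimethylsilyl)oxy]-6,6-dimethoxydocosa-12,21-dien-10-yn-3-yl methanesulfonate | C=CCCCCCCC/C=C/C#CCCCC(OC)(OC)CC[C@@H](OS(C)(=O)=O)CCO[Si](C)(C)C(C)(C)C | intermediate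
18 | tert-butyl{[(3S,12E)-3-hydroperoxy-6,6-dimethoxydocosa-12,21-dien-10-yn-1-yl]oxy}dimethylsilane | C=CCCCCCCC/C=C/C#CCCCC(OC)(OC)CC[C@H](OO)CCO[Si](C)(C)C(C)(C)C | intermediate
19 | tert-butyl{2-[(3S)-6-[(E)-hexadeca-6,15-dien-4-yn-1-yl]-6-methoxy-1,2-dioxan-3-yl]ethoxy}dimethylsilane (C6 epimers, equilibrating) | C=CCCCCCCC/C=C/C#CCCCC1(OC)CC[C@@H](CCO[Si](C)(C)C(C)(C)C)OO1 | intermediate (not isolated)
20 | 2-[(3S,6R)-6-[(E)-hexadeca-6,15-dien-4-yn-1-yl]-6-methoxy-1,2-dioxan-3-yl]ethan-1-ol | C=CCCCCCCC/C=C/C#CCCC[C@]1(OC)CC[C@@H](CCO)OO1 | intermediate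
21 | 2-[(3S,6R)-6-[(E)-hexadeca-6,15-dien-4-yn-1-yl]-6-methoxy-1,2-dioxan-3-yl]acetic acid | C=CCCCCCCC/C=C/C#CCCC[C@]1(OC)CC[C@@H](CC(=O)O)OO1 | target

## Step count and risks

Total: 15 steps. Longest linear sequence: 11 steps (steps 1–7 and 12–15); the chain branch (steps 8–11) is 4 steps.

**Step 12 (proposed new method).** The primary alkyl radical may add too slowly to the electron-rich enol ether and be lost by addition to the enyne or alkene of another chain molecule or by hydrogen abstraction, and the cation may lose a proton or alkylate a second enol ether instead of taking up methanol. The fallback makes the same C–C bond by known carbanion chemistry; it sets out from 12 and 6 and returns at 17. Sonogashira coupling of 12 with but-3-yn-1-ol should give (E)-pentadeca-5,14-dien-3-yn-1-ol F1, which I2/PPh3/imidazole converts into (E)-15-iodopentadeca-1,10-dien-12-yne F2. Alcohol 6 is silylated with Et3SiCl/imidazole to the bis-silyl ether F3, Wacker oxidation gives the methyl ketone F4, and 1,1-dimethylhydrazine gives the N,N-dimethylhydrazone F5. Deprotonation with LDA at the methyl group and alkylation with F2 should give the chain-extended hydrazone F6. Aqueous oxalic acid cleaves the hydrazone and the triethylsilyl ether to the hydroxy ketone F7, MsCl/Et3N gives the keto mesylate F8, and MeOSiMe3/TMSOTf ketalisation gives 17.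

**Step 13.** Hydroperoxide anion may act as a base, so that E2 elimination of the secondary mesylate, or over-alkylation to a dialkyl peroxide, erodes the substitution. The fallback attaches the peroxide to C6 first and closes the ring by intramolecular alkylation; it sets out from 17 and returns at 19. Exchange of one methoxy group of 17 with anhydrous H2O2 in ether under acid catalysis should give the hydroperoxy ketal F9. KOtBu/18-crown-6 in toluene then closes the dioxane by 6-exo-tet displacement of the mesylate with inversion, giving 19, which the conditions of step 14 convert into 20.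

**Step 7.** Deprotonation of the oxocarbenium ion may not discriminate well enough between the methyl and the methylene group; the internal enol ether would place the new C–C bond on the wrong carbon in step 12. The fallback builds the enol ether regiospecifically by carbonyl methylenation; it sets out from 7 and returns at 10. Ozonolysis of the terminal alkene of 7 in CH2Cl2/MeOH with NaOH at −78 °C should give directly the one-carbon-shorter methyl ester, methyl (R)-6-[(tert-butyldimethylsilyl)oxy]-4-[(methylsulfonyl)oxy]hexanoate F10. Tebbe methylenation of the ester carbonyl then gives 10.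

## Further compounds

F1 | step 12 | (E)-pentadeca-5,14-dien-3-yn-1-ol | C=CCCCCCCC/C=C/C#CCCO
F2 | step 12 | (E)-15-iodopentadeca-1,10-dien-12-yne | C=CCCCCCCC/C=C/C#CCCI
F3 | step 12 | (R)-tert-butyldimethyl({3-[(triethylsilyl)oxy]hept-6-en-1-yl}oxy)silane | C=CCC[C@@H](O[Si](CC)(CC)CC)CCO[Si](C)(C)C(C)(C)C
F4 | step 12 | (R)-7-[(tert-butyldimethylsilyl)oxy]-5-[(triethylsilyl)oxy]heptan-2-one | CC(=O)CC[C@@H](O[Si](CC)(CC)CC)CCO[Si](C)(C)C(C)(C)C
F5 | step 12 | N,N-dimethylhydrazone of (R)-7-[(tert-butyldimethylsilyl)oxy]-5-[(triethylsilyl)oxy]heptan-2-one | CC(=NN(C)C)CC[C@@H](O[Si](CC)(CC)CC)CCO[Si](C)(C)C(C)(C)C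
F6 | step 12 | N,N-dimethylhydrazone of (3R,12E)-1-[(tert-butyldimethylsilyl)oxy]-3-[(triethylsilyl)oxy]docosa-12,21-dien-10-yn-6-one | C=CCCCCCCC/C=C/C#CCCCC(=NN(C)C)CC[C@@H](O[Si](CC)(CC)CC)CCO[Si](C)(C)C(C)(C)C
F7 | step 12 | (3R,12E)-1-[(tert-butyldimethylsilyl)oxy]-3-hydroxydocosa-12,21-dien-10-yn-6-one | C=CCCCCCCC/C=C/C#CCCCC(=O)CC[C@@H](O)CCO[Si](C)(C)C(C)(C)C
F8 | step 12 | (3R,12E)-1-[(tert-butyldimethylsilyl)oxy]-6-oxodocosa-12,21-dien-10-yn-3-yl methanesulfonate | C=CCCCCCCC/C=C/C#CCCCC(=O)CC[C@@H](OS(C)(=O)=O)CCO[Si](C)(C)C(C)(C)C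
F9 | step 13 | (3R,12E)-1-[(tert-butyldimethylsilyl)oxy]-6-hydroperoxy-6-methoxydocosa-12,21-dien-10-yn-3-yl methanesulfonate (C6 epimers) | C=CCCCCCCC/C=C/C#CCCCC(OC)(OO)CC[C@@H](OS(C)(=O)=O)CCO[Si](C)(C)C(C)(C)C
F10 | step 7 | methyl (R)-6-[(tert-butyldimethylsilyl)oxy]-4-[(methylsulfonyl)oxy]hexanoate | COC(=O)CC[C@@H](OS(C)(=O)=O)CCO[Si](C)(C)C(C)(C)C
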